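**Plan**

1. The tert-butyl ester is cleaved last. Before that, the cyclopentanone (C1–C2–C3–C3a–C7a) is traced back to a six-membered ring B with one extra carbonyl carbon between C1 and C3, a trans-fused cyclohexane-1,2-dione; it is contracted by benzilic acid rearrangement and oxidative decarboxylation.
2. Enabling feature: C2 is a carbonyl flanked by two enolisable CH centres (C1–Me, C3–Et), while the fusion atoms C3a and C7a are β to it. Either carbonyl carbon of the dione can therefore be excised with the same result, the trans junction is never touched, and C1/C3 are set at the end by equilibration.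
3. The dione comes from a decalone, cut at C4a–C8a and C1–C2 (decalin numbering) by an intramolecular Diels–Alder reaction of a one-carbon homologue of the polyene ketone presumed in the biosynthesis.
4. Forward: (R)-methylsuccinate half ester → three E-selective olefinations → triene aldehyde 7; vinylogous Mukaiyama aldol with silyl dienolate 11; oxidation; cycloaddition (cyclohexene ring A and ring B together); α-oxygenation; contraction of ring B; deprotection.
5. Stereochemistry: the one purchased stereocentre (R) fixes the diene face by allylic 1,3-strain; the E olefin geometries and the endo-ester/anti-tether transition state set C3a, C4, C5 and C7a; C1 and C3 are settled thermodynamically α to the ketone.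

Key step: step 14

Assumption: compound 1, acid 8 and the two formyl-stabilised phosphoranes are taken as catalogue chemicals; C1–C7a refer to the indene skeleton of the target, and decalin intermediates carry naphthalene numbers.

**Route**

Step 1
Reactants: 1 (2R)-4-tert-butoxy-2-methyl-4-oxobutanoic acid
Product: 2 tert-butyl (3R)-4-hydroxy-3-methylbutanoate
Conditions: BH3·SMe2, THF, 0 °C to rt; then H2O
Reagents that add atoms: none
Why: Borane reduces the free carboxylic acid through its acyloxyborane much faster than the tert-butyl ester (chemoselective borane reduction), and the stereocentre is not involved.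

Step 2
Reactants: 2 tert-butyl (3R)-4-hydroxy-3-methylbutanoate
Product: 3 tert-butyl (3R)-3-methyl-4-oxobutanoate
Conditions: Dess–Martin periodinane, CH2Cl2, 0 °C to rt
Reagents that add atoms: none
Why: Dess–Martin oxidation of the primary alcohol stops at the aldehyde under near-neutral conditions, so the α-methyl stereocentre should not epimerise.

Step 3
Reactants: 3 tert-butyl (3R)-3-methyl-4-oxobutanoate
Product: 4 tert-butyl (3R,4E)-3,5-dimethyl-6-oxohex-4-enoate
Conditions: Ph3P=C(CH3)CHO, toluene, 80 °C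
Reagents that add atoms: 2-(triphenylphosphoranylidene)propanal, CC(C=O)=P(c1ccccc1)(c1ccccc1)c1ccccc1
Why: Wittig olefination with a formyl-stabilised ylide should give the E trisubstituted enal and is too weakly basic to epimerise the α-stereocentre of 3.

Step 4
Reactants: 4 tert-butyl (3R,4E)-3,5-dimethyl-6-oxohex-4-enoate
Product: 5 tert-butyl (3R,4E,6E)-7-ethyl-3,5-dimethyl-8-oxoocta-4,6-dienoate
Conditions: Ph3P=C(C2H5)CHO, toluene, 110 °C
Reagents that add atoms: 2-(triphenylphosphoranylidene)butanal, CCC(C=O)=P(c1ccccc1)(c1ccccc1)c1ccccc1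
Why: A second Wittig olefination with the homologous formyl ylide extends the enal to the E,E dienal (formyl group anti to the chain), and the more hindered, less electrophilic product should resist further olefination.

Step 5
Reactants: 5 tert-butyl (3R,4E,6E)-7-ethyl-3,5-dimethyl-8-oxoocta-4,6-dienoate
Product: 6 tert-butyl (3R,4E,6E,8E)-7-ethyl-3,5-dimethyl-9-phenylnona-4,6,8-trienoate
Conditions: (EtO)2P(O)CH2Ph, KOt-Bu, THF, −78 °C to rt (anion pre-formed)
Reagents that add atoms: diethyl benzylphosphonate, CCOP(=O)(Cc1ccccc1)OCC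
Why: Horner–Wadsworth–Emmons olefination with the benzylphosphonate anion should give the E styryl double bond, and the tert-butyl ester is inert to tert-butoxide.

Step 6
Reactants: 6 tert-butyl (3R,4E,6E,8E)-7-ethyl-3,5-dimethyl-9-phenylnona-4,6,8-trienoate
Product: 7 (3R,4E,6E,8E)-7-ethyl-3,5-dimethyl-9-phenylnona-4,6,8-trienal
Conditions: i-Bu2AlH, CH2Cl2, −78 °C; aqueous potassium sodium tartrate
Reagents that add atoms: none
Why: At −78 °C the aluminium hemiacetal formed from the tert-butyl ester is stable and collapses to the aldehyde only on work-up (partial ester reduction); the stereocentre is β to the carbonyl and cannot epimerise.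

Step 7
Reactants: 8 (2E)-2-ethylhex-2-enoic acid
Product: 9 tert-butyl (2E)-2-ethylhex-2-enoate
Conditions: tert-butyl 2,2,2-trichloroacetimidate, BF3·OEt2 (cat.), cyclohexane–CH2Cl2, rt
Reagents that add atoms: tert-butyl 2,2,2-trichloroacetimidate, CC(C)(C)OC(=N)C(Cl)(Cl)Cl
Why: Acid-catalysed O-alkylation by the trichloroacetimidate transfers a tert-butyl cation to the acid; the olefin geometry of the acid is immaterial because step 8 passes through the dienolate.

Step 8
Reactants: 9 tert-butyl (2E)-2-ethylhex-2-enoate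
Product: 11 {[(3E)-1-tert-butoxy-2-ethylhexa-1,3-dien-1-yl]oxy}trimethylsilane, via lithium dienolate 10 (not isolated)
Conditions: LiN(i-Pr)2, THF–DMPU, −78 °C; then Me3SiCl
Reagents that add atoms: chlorotrimethylsilane, C[Si](C)(C)Cl
Why: Deprotonation at the γ-methylene gives the extended lithium dienolate, which is silylated on oxygen to the vinylketene silyl acetal (silyl dienol ether formation).

Step 9
Reactants: 7 (3R,4E,6E,8E)-7-ethyl-3,5-dimethyl-9-phenylnona-4,6,8-trienal; 11 {[(3E)-1-tert-butoxy-2-ethylhexa-1,3-dien-1-yl]oxy}trimethylsilane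
Product: 13 tert-butyl (2E,7R,8E,10E,12E)-2,4,11-triethyl-5-hydroxy-7,9-dimethyl-13-phenyltrideca-2,8,10,12-tetraenoate (C4/C5 diastereomer mixture), via trimethylsilyl ether 12 (not isolated)
Conditions: B(C6F5)3 (5 mol %), CH2Cl2, −78 °C; then 1 M HCl, THF, 0 °C
Reagents that add atoms: none
Why: Vinylogous Mukaiyama aldol addition: the activated aldehyde is attacked by the γ-carbon of the α-substituted silyl dienolate (α-attack is sterically disfavoured), regenerating the E enoate; the two new stereocentres are harmless because C5 is oxidised in step 10 and C4 then becomes epimerisable.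

Step 10
Reactants: 13 tert-butyl (2E,7R,8E,10E,12E)-2,4,11-triethyl-5-hydroxy-7,9-dimethyl-13-phenyltrideca-2,8,10,12-tetraenoate
Product: 14 tert-butyl (2E,7R,8E,10E,12E)-2,4,11-triethyl-7,9-dimethyl-5-oxo-13-phenyltrideca-2,8,10,12-tetraenoate (C4 epimers)
Conditions: Dess–Martin periodinane, CH2Cl2, 0 °C
Reagents that add atoms: none
Why: Dess–Martin oxidation converts the secondary alcohol into the ketone under mild, non-basic conditions that should leave the β,γ-unsaturated ketone unisomerised.

Step 11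
Reactants: 14 tert-butyl (2E,7R,8E,10E,12E)-2,4,11-triethyl-7,9-dimethyl-5-oxo-13-phenyltrideca-2,8,10,12-tetraenoate
Product: 15 tert-butyl (1R,2S,4aS,5R,8aR)-1,2,8-triethyl-4,5-dimethyl-7-oxo-2-[(E)-2-phenylethenyl]-1,2,4a,5,6,7,8,8a-octahydronaphthalene-1-carboxylate (C8 epimers, interconverting)
Conditions: toluene (dilute, degassed), 2,6-di-tert-butyl-4-methylphenol (cat.), 130 °C, sealed tube
Reagents that add atoms: none
Why: Intramolecular Diels–Alder reaction of a 1,3,9-decatriene: allylic 1,3-strain between the C7 substituents and the C9 methyl keeps C7–H in the diene plane and puts the tether on the reacting face, and the E enoate should react with its ester endo and the tether anti in a chair-like transition state, which gives the trans ring junction (C4a, C8a) and both quaternary centres (C1, C2) at once, while C4 of 14 and C8 of 15 equilibrate by enolisation.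

Step 12
Reactants: 15 tert-butyl (1R,2S,4aS,5R,8aR)-1,2,8-triethyl-4,5-dimethyl-7-oxo-2-[(E)-2-phenylethenyl]-1,2,4a,5,6,7,8,8a-octahydronaphthalene-1-carboxylate
Product: 17 tert-butyl (1R,2S,4aR,5S,8aR)-1,2,8-triethyl-6-hydroxy-4,5-dimethyl-7-oxo-2-[(E)-2-phenylethenyl]-1,2,4a,5,6,7,8,8a-octahydronaphthalene-1-carboxylate (C6 and C8 epimers), via potassium enolate 16 (not isolated)
Conditions: KN(SiMe3)2, THF, −78 °C; then 3-phenyl-2-(phenylsulfonyl)oxaziridine; then AcOH
Reagents that add atoms: 3-phenyl-2-(phenylsulfonyl)oxaziridine, O=S(=O)(N1OC1c1ccccc1)c1ccccc1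
Why: The amide base removes the less hindered C6 methylene proton under kinetic control (C8 is a shielded methine) and the potassium enolate is oxygenated by the N-sulfonyloxaziridine (enolate α-hydroxylation); the configuration of the new carbinol is immaterial.

Step 13
Reactants: 17 tert-butyl (1R,2S,4aR,5S,8aR)-1,2,8-triethyl-6-hydroxy-4,5-dimethyl-7-oxo-2-[(E)-2-phenylethenyl]-1,2,4a,5,6,7,8,8a-octahydronaphthalene-1-carboxylate
Product: 18 tert-butyl (1R,2S,4aR,8aR)-1,2,8-triethyl-4,5-dimethyl-6,7-dioxo-2-[(E)-2-phenylethenyl]-1,2,4a,5,6,7,8,8a-octahydronaphthalene-1-carboxylate (in equilibrium with its diosphenol tautomers; C5 and C8 labile)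
Conditions: Dess–Martin periodinane, CH2Cl2, rt
Reagents that add atoms: none
Why: Dess–Martin oxidation of the acyloin gives the 1,2-dione, and any α-ketol isomer of 17 would give the same dione.

Step 14
Reactants: 18 tert-butyl (1R,2S,4aR,8aR)-1,2,8-triethyl-4,5-dimethyl-6,7-dioxo-2-[(E)-2-phenylethenyl]-1,2,4a,5,6,7,8,8a-octahydronaphthalene-1-carboxylate
Product: 20 (3aR,4R,5S,7aR)-4-(tert-butoxycarbonyl)-3,4,5-triethyl-2-hydroxy-1,7-dimethyl-5-[(E)-2-phenylethenyl]-2,3,3a,4,5,7a-hexahydro-1H-indene-2-carboxylic acid (mixture at C1/C2/C3), via potassium carboxylate 19 (not isolated)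
Conditions: KOH, 1,4-dioxane–H2O, argon, 100 °C; then 1 M HCl
Reagents that add atoms: potassium hydroxide, [K+].[OH-]
Why: Hydroxide adds to one carbonyl of the 1,2-dione (present mainly as its diosphenol) and the resulting alkoxide drives a 1,2-shift of the neighbouring ring carbon (C5 or C8) onto the adjacent carbonyl carbon, giving the carboxylate of the ring-contracted α-hydroxy acid (benzilic acid rearrangement). The closest known reaction type is the benzilic acid ring contraction of 3,6-dialkylcyclohexane-1,2-diones (diosphenols) to 2,5-dialkyl-1-hydroxycyclopentanecarboxylic acids, also used to contract ring A of steroid diosphenols. The five-membered ring is closed by this 1,2-carbon shift inside the tetrahedral adduct, with retention at the migrating carbon and no bond change at the fusion atoms, so C4a and C8a keep the trans junction set in step 11. The only new stereocentre, the carbinol carbon C2, is inconsequential because step 15 turns it into the carbonyl carbon, and C1/C3 are left to later thermodynamic control. Regioselectivity is not needed, since attack at either carbonyl and migration of either α-carbon lead to the same skeleton after step 15; what is needed is chemoselectivity for rearrangement over oxidative C–C cleavage and ester hydrolysis, which exclusion of oxygen and the base-inert, neopentyl-type tert-butyl ester should secure.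

Step 15
Reactants: 20 (3aR,4R,5S,7aR)-4-(tert-butoxycarbonyl)-3,4,5-triethyl-2-hydroxy-1,7-dimethyl-5-[(E)-2-phenylethenyl]-2,3,3a,4,5,7a-hexahydro-1H-indene-2-carboxylic acid
Product: 22 tert-butyl (1S,3S,3aR,4R,5S,7aR)-3,4,5-triethyl-1,7-dimethyl-2-oxo-5-[(E)-2-phenylethenyl]-2,3,3a,4,5,7a-hexahydro-1H-indene-4-carboxylate, via C1/C3-epimeric ketone mixture 21 (not isolated)
Conditions: Pb(OAc)4, CH2Cl2–AcOH, 0 °C; then DBU, toluene, 60 °C
Reagents that add atoms: none
Why: Tetravalent lead forms a cyclic lead ester of the α-hydroxy acid that fragments with loss of CO2 (oxidative decarboxylation), so the carbinol carbon becomes the C2 carbonyl; DBU then equilibrates C1 and C3 through the enolates to the isomer with the methyl anti to C7 and the ethyl anti to the quaternary C4, which avoids contacts with the C7 methyl and the C4 substituents.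

Step 16
Reactants: 22 tert-butyl (1S,3S,3aR,4R,5S,7aR)-3,4,5-triethyl-1,7-dimethyl-2-oxo-5-[(E)-2-phenylethenyl]-2,3,3a,4,5,7a-hexahydro-1H-indene-4-carboxylate
Product: 24 (1S,3S,3aR,4R,5S,7aR)-3,4,5-triethyl-1,7-dimethyl-2-oxo-5-[(E)-2-phenylethenyl]-2,3,3a,4,5,7a-hexahydro-1H-indene-4-carboxylic acid, via trimethylsilyl ester 23 (not isolated)
Conditions: Me3SiOTf, 2,6-lutidine, CH2Cl2, 0 °C to rt; then H2O
Reagents that add atoms: none
Why: The silyl triflate activates the ester carbonyl and the tert-butyl group leaves as its cation (isobutene after proton loss to lutidine), an alkyl–oxygen cleavage that needs no attack at the shielded carbonyl and avoids free strong acid, which could lactonise the γ,δ-unsaturated acid; the silyl ester is hydrolysed on work-up.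

**Compound list**

1 | (2R)-4-tert-butoxy-2-methyl-4-oxobutanoic acid | C[C@H](CC(=O)OC(C)(C)C)C(=O)O | starting material
2 | tert-butyl (3R)-4-hydroxy-3-methylbutanoate | C[C@H](CC(=O)OC(C)(C)C)CO | intermediate
3 | tert-butyl (3R)-3-methyl-4-oxobutanoate | C[C@H](CC(=O)OC(C)(C)C)C=O | intermediate
4 | tert-butyl (3R,4E)-3,5-dimethyl-6-oxohex-4-enoate | C[C@H](CC(=O)OC(C)(C)C)/C=C(\C)C=O | intermediate
5 | tert-butyl (3R,4E,6E)-7-ethyl-3,5-dimethyl-8-oxoocta-4,6-dienoate | C[C@H](CC(=O)OC(C)(C)C)/C=C(\C)/C=C(\CC)C=O | intermediate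
6 | tert-butyl (3R,4E,6E,8E)-7-ethyl-3,5-dimethyl-9-phenylnona-4,6,8-trienoate | C[C@H](CC(=O)OC(C)(C)C)/C=C(\C)/C=C(\CC)/C=C/c1ccccc1 | intermediate
7 | (3R,4E,6E,8E)-7-ethyl-3,5-dimethyl-9-phenylnona-4,6,8-trienal | C[C@H](CC=O)/C=C(\C)/C=C(\CC)/C=C/c1ccccc1 | intermediate
8 | (2E)-2-ethylhex-2-enoic acid | CCC/C=C(\CC)C(=O)O | starting material
9 | tert-butyl (2E)-2-ethylhex-2-enoate | CCC/C=C(\CC)C(=O)OC(C)(C)C | intermediate
10 | lithium (3E)-1-tert-butoxy-2-ethylhexa-1,3-dien-1-olate (lithium dienolate of 9) | CC/C=C/C(CC)=C([O-])OC(C)(C)C.[Li+] | intermediate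
11 | {[(3E)-1-tert-butoxy-2-ethylhexa-1,3-dien-1-yl]oxy}trimethylsilane (ketene acetal geometry mixed) | CC/C=C/C(CC)=C(OC(C)(C)C)O[Si](C)(C)C | intermediate
12 | tert-butyl (2E,7R,8E,10E,12E)-2,4,11-triethyl-7,9-dimethyl-13-phenyl-5-[(trimethylsilyl)oxy]trideca-2,8,10,12-tetraenoate (C4/C5 mixture) | C[C@H](CC(O[Si](C)(C)C)C(CC)/C=C(\CC)C(=O)OC(C)(C)C)/C=C(\C)/C=C(\CC)/C=C/c1ccccc1 | intermediate
13 | tert-butyl (2E,7R,8E,10E,12E)-2,4,11-triethyl-5-hydroxy-7,9-dimethyl-13-phenyltrideca-2,8,10,12-tetraenoate (C4/C5 mixture) | C[C@H](CC(O)C(CC)/C=C(\CC)C(=O)OC(C)(C)C)/C=C(\C)/C=C(\CC)/C=C/c1ccccc1 | intermediate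
14 | tert-butyl (2E,7R,8E,10E,12E)-2,4,11-triethyl-7,9-dimethyl-5-oxo-13-phenyltrideca-2,8,10,12-tetraenoate (C4 epimers) | C[C@H](CC(=O)C(CC)/C=C(\CC)C(=O)OC(C)(C)C)/C=C(\C)/C=C(\CC)/C=C/c1ccccc1 | intermediate
15 | tert-butyl (1R,2S,4aS,5R,8aR)-1,2,8-triethyl-4,5-dimethyl-7-oxo-2-[(E)-2-phenylethenyl]-1,2,4a,5,6,7,8,8a-octahydronaphthalene-1-carboxylate (C8 epimers) | CCC1C(=O)C[C@@H](C)[C@@H]2C(C)=C[C@@](/C=C/c3ccccc3)(CC)[C@](CC)(C(=O)OC(C)(C)C)[C@H]21 | intermediate
16 | potassium 6-en-7-olate of 15 (kinetic enolate) | CCC1C([O-])=C[C@@H](C)[C@@H]2C(C)=C[C@@](/C=C/c3ccccc3)(CC)[C@](CC)(C(=O)OC(C)(C)C)[C@H]21.[K+] | intermediate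
17 | tert-butyl (1R,2S,4aR,5S,8aR)-1,2,8-triethyl-6-hydroxy-4,5-dimethyl-7-oxo-2-[(E)-2-phenylethenyl]-1,2,4a,5,6,7,8,8a-octahydronaphthalene-1-carboxylate (C6 and C8 epimers) | CCC1C(=O)C(O)[C@@H](C)[C@@H]2C(C)=C[C@@](/C=C/c3ccccc3)(CC)[C@](CC)(C(=O)OC(C)(C)C)[C@H]21 | intermediate
18 | tert-butyl (1R,2S,4aR,8aR)-1,2,8-triethyl-4,5-dimethyl-6,7-dioxo-2-[(E)-2-phenylethenyl]-1,2,4a,5,6,7,8,8a-octahydronaphthalene-1-carboxylate (diketo form drawn) | CCC1C(=O)C(=O)C(C)[C@@H]2C(C)=C[C@@](/C=C/c3ccccc3)(CC)[C@](CC)(C(=O)OC(C)(C)C)[C@H]21 | intermediate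
19 | potassium salt of 20 (2-carboxylate) | CCC1C(O)(C(=O)[O-])C(C)[C@@H]2C(C)=C[C@@](/C=C/c3ccccc3)(CC)[C@](CC)(C(=O)OC(C)(C)C)[C@H]21.[K+] | intermediate
20 | (3aR,4R,5S,7aR)-4-(tert-butoxycarbonyl)-3,4,5-triethyl-2-hydroxy-1,7-dimethyl-5-[(E)-2-phenylethenyl]-2,3,3a,4,5,7a-hexahydro-1H-indene-2-carboxylic acid (mixture at C1/C2/C3) | CCC1C(O)(C(=O)O)C(C)[C@@H]2C(C)=C[C@@](/C=C/c3ccccc3)(CC)[C@](CC)(C(=O)OC(C)(C)C)[C@H]21 | intermediate
21 | tert-butyl (3aR,4R,5S,7aR)-3,4,5-triethyl-1,7-dimethyl-2-oxo-5-[(E)-2-phenylethenyl]-2,3,3a,4,5,7a-hexahydro-1H-indene-4-carboxylate (C1/C3 epimer mixture) | CCC1C(=O)C(C)[C@@H]2C(C)=C[C@@](/C=C/c3ccccc3)(CC)[C@](CC)(C(=O)OC(C)(C)C)[C@H]21 | intermediate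
22 | tert-butyl (1S,3S,3aR,4R,5S,7aR)-3,4,5-triethyl-1,7-dimethyl-2-oxo-5-[(E)-2-phenylethenyl]-2,3,3a,4,5,7a-hexahydro-1H-indene-4-carboxylate | CC[C@@H]1C(=O)[C@@H](C)[C@@H]2C(C)=C[C@@](/C=C/c3ccccc3)(CC)[C@](CC)(C(=O)OC(C)(C)C)[C@H]21 | intermediate
23 | trimethylsilyl (1S,3S,3aR,4R,5S,7aR)-3,4,5-triethyl-1,7-dimethyl-2-oxo-5-[(E)-2-phenylethenyl]-2,3,3a,4,5,7a-hexahydro-1H-indene-4-carboxylate | CC[C@@H]1C(=O)[C@@H](C)[C@@H]2C(C)=C[C@@](/C=C/c3ccccc3)(CC)[C@](CC)(C(=O)O[Si](C)(C)C)[C@H]21 | intermediate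
24 | (1S,3S,3aR,4R,5S,7aR)-3,4,5-triethyl-1,7-dimethyl-2-oxo-5-[(E)-2-phenylethenyl]-2,3,3a,4,5,7a-hexahydro-1H-indene-4-carboxylic acid | CC[C@@H]1C(=O)[C@@H](C)[C@@H]2C(C)=C[C@@](/C=C/c3ccccc3)(CC)[C@](CC)(C(=O)O)[C@H]21 | target

**Step count and risks**

Total steps: 16. Longest linear sequence: 14 (steps 1–6 and 9–16).

Steps most likely to fail:

Step 11 (cycloaddition). What may go wrong: the endo-ester/anti-tether and exo/syn transition states may not be discriminated well, because peri strain develops between the C8 ethyl group and the C1 substituents, and cis-fused isomers would form; the C2=C3 double bond of 14 may also migrate into conjugation with the C5 ketone before cycloaddition. Fallback: set out from alcohol 13 and cyclise one oxidation level lower. Silylation (t-BuMe2SiOTf, 2,6-lutidine, CH2Cl2) gives the tert-butyldimethylsilyl ether F1, which has no enolisable position and tolerates 150 °C or Me2AlCl. The cycloaddition then gives the silyloxy octahydronaphthalene F2, Bu4NF in THF frees the alcohol F3, and Dess–Martin oxidation returns to the route at 15.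

Step 14 (ring contraction). What may go wrong: the diosphenolate may resist hydroxide addition so that the 1,2-shift stalls, while adventitious oxygen cleaves the dione to the seco-diacid or vinylogous enolisation through C4a erodes the ring junction. Fallback: set out from decalone 15 and contract ring B by a Wolff rearrangement. Diazo transfer to the C6 methylene (2,4,6-triisopropylbenzenesulfonyl azide, KOH, Bu4NBr, 18-crown-6, benzene–H2O) gives the α-diazo ketone F4. Irradiation at 365 nm in THF–H2O gives the ring-contracted cyclopentanecarboxylic acid F5. Oxygenation of its dianion (LiN(i-Pr)2, THF, then O2) gives the α-hydroperoxy acid F6, which loses CO2 and water on acidic work-up and so comes back to the route at ketone mixture 21, equilibrated with DBU to 22 as in step 15.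

Step 9 (fragment coupling). What may go wrong: bond formation through the α-carbon of the silyl dienolate (branched, deconjugated adduct), or Lewis-acid-induced isomerisation and oligomerisation of the aryl triene. Fallback: set out from aldehyde 7 and make the same bond by a classical aldol addition followed by olefination. The lithium enolate of N-methoxy-N-methylbutanamide (LiN(i-Pr)2, THF, −78 °C) adds to 7 to give the β-hydroxy amide F7. LiAlH4 at −78 °C reduces the amide to the β-hydroxy aldehyde F8, which is treated at once with tert-butyl 2-(triphenylphosphoranylidene)butanoate (toluene, 50 °C) to give the E enoate and return to the route at 13.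

Further compounds

F1 | step 11 | tert-butyl (2E,7R,8E,10E,12E)-5-[(tert-butyldimethylsilyl)oxy]-2,4,11-triethyl-7,9-dimethyl-13-phenyltrideca-2,8,10,12-tetraenoate (C4/C5 mixture) | C[C@H](CC(O[Si](C)(C)C(C)(C)C)C(CC)/C=C(\CC)C(=O)OC(C)(C)C)/C=C(\C)/C=C(\CC)/C=C/c1ccccc1
F2 | step 11 | tert-butyl (1R,2S,4aS,5R,8aR)-7-[(tert-butyldimethylsilyl)oxy]-1,2,8-triethyl-4,5-dimethyl-2-[(E)-2-phenylethenyl]-1,2,4a,5,6,7,8,8a-octahydronaphthalene-1-carboxylate (C7/C8 mixture) | CCC1C(O[Si](C)(C)C(C)(C)C)C[C@@H](C)[C@@H]2C(C)=C[C@@](/C=C/c3ccccc3)(CC)[C@](CC)(C(=O)OC(C)(C)C)[C@H]21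
F3 | step 11 | tert-butyl (1R,2S,4aS,5R,8aR)-1,2,8-triethyl-7-hydroxy-4,5-dimethyl-2-[(E)-2-phenylethenyl]-1,2,4a,5,6,7,8,8a-octahydronaphthalene-1-carboxylate (C7/C8 mixture) | CCC1C(O)C[C@@H](C)[C@@H]2C(C)=C[C@@](/C=C/c3ccccc3)(CC)[C@](CC)(C(=O)OC(C)(C)C)[C@H]21
F4 | step 14 | tert-butyl (1R,2S,4aR,5S,8aR)-6-diazo-1,2,8-triethyl-4,5-dimethyl-7-oxo-2-[(E)-2-phenylethenyl]-1,2,4a,5,6,7,8,8a-octahydronaphthalene-1-carboxylate (C8 epimers) | CCC1C(=O)C(=[N+]=[N-])[C@@H](C)[C@@H]2C(C)=C[C@@](/C=C/c3ccccc3)(CC)[C@](CC)(C(=O)OC(C)(C)C)[C@H]21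
F5 | step 14 | (1S,3aS,4R,5S,7aS)-4-(tert-butoxycarbonyl)-3,4,5-triethyl-1,7-dimethyl-5-[(E)-2-phenylethenyl]-2,3,3a,4,5,7a-hexahydro-1H-indene-2-carboxylic acid (C2/C3 mixture) | CCC1C(C(=O)O)[C@@H](C)[C@@H]2C(C)=C[C@@](/C=C/c3ccccc3)(CC)[C@](CC)(C(=O)OC(C)(C)C)[C@H]21
F6 | step 14 | (1S,3aR,4R,5S,7aR)-4-(tert-butoxycarbonyl)-3,4,5-triethyl-2-hydroperoxy-1,7-dimethyl-5-[(E)-2-phenylethenyl]-2,3,3a,4,5,7a-hexahydro-1H-indene-2-carboxylic acid (C2/C3 mixture) | CCC1C(OO)(C(=O)O)[C@@H](C)[C@@H]2C(C)=C[C@@](/C=C/c3ccccc3)(CC)[C@](CC)(C(=O)OC(C)(C)C)[C@H]21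
F7 | step 9 | (5R,6E,8E,10E)-2,9-diethyl-3-hydroxy-N-methoxy-N,5,7-trimethyl-11-phenylundeca-6,8,10-trienamide (C2/C3 mixture) | C[C@H](CC(O)C(CC)C(=O)N(C)OC)/C=C(\C)/C=C(\CC)/C=C/c1ccccc1
F8 | step 9 | (5R,6E,8E,10E)-2,9-diethyl-3-hydroxy-5,7-dimethyl-11-phenylundeca-6,8,10-trienal (C2/C3 mixture) | C[C@H](CC(O)C(CC)C=O)/C=C(\C)/C=C(\CC)/C=C/c1ccccc1
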